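Everything rests on building ring B rather than joining two finished arenes. Ring B carries its ether oxygen (C1') and hydroxyl (C6') on neighbouring carbons. Its C4' bromine sits para to the ether oxygen and meta to the hydroxyl, where no phenol-directed bromination can reach. A [4+2] cycloaddition of an aryl ynol ether with a 3-oxygenated 5-bromo-2-pyrone, followed by loss of CO2, forms C1'–C6' and C2'–C3'. It closes ring B as a benzene and delivers both oxygens and the C4' bromine in place. The precursors are 5-bromo-2-oxo-2H-pyran-3-yl acetate and 1-(ethynyloxy)-2-methoxybenzene. Deprotection and hydroxyl-directed bromination at C3', C5' (ring B) and C3, C5 (ring A) finish the synthesis.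

Key step: step 5

Atom labels:
- Ring B: C1' (ether O), C2' (H), C3' to C5' (Br), C6' (OH).
- Ring A: C1 (ether O), C2 (OH), C3 (Br), C4 (H), C5 (Br), C6 (H).
- The target has no stereocentre.

Design remark: the C6' oxygen rides on the pyrone as an acetate, not as an alkyl ether.
- An alkoxy group at C3 is a pi donor. It raises the pyrone LUMO and works against an inverse-demand cycloaddition.
- Acetoxy has a Hammett para constant close to that of bromine, so the diene keeps the electronic profile of 3,5-dibromo-2-pyrone.
- The more reactive diene allows a lower temperature, which suits the heat-sensitive ynol ether.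
- The acetate costs no extra step and leaves in the same flask as the ring A methyl group.

Assumption: 3,5-dibromo-2H-pyran-2-one, 2-methoxyphenol and trichloroethylene are taken as purchased catalogue compounds.

Step 1
Reactants: 1 3,5-dibromo-2H-pyran-2-one
Product: 3 5-bromo-3-hydroxy-2H-pyran-2-one, via C3 pinacol boronate 2 (not isolated)
Conditions: B2pin2 (1.05 equiv), PdCl2(dppf) (5 mol %), KOAc, 1,4-dioxane, 80 °C; filter through Celite; then Me3NO (3 equiv), THF, rt; acidic aqueous work-up
Reagents that add atoms: trimethylamine N-oxide, C[N+](C)(C)[O-] (oxygen at C3 of 3); bis(pinacolato)diboron, CC1(C)OB(OC1(C)C)B1OC(C)(C)C(C)(C)O1 (boryl group of 2)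
Why: Miyaura borylation and oxidation of the resulting boronate: zerovalent palladium inserts into this dibromide preferentially at C3–Br, the bond next to the lactone carbonyl, as its Stille, Suzuki and Sonogashira couplings and its stannylation show, bromo-2-pyrones are established borylation substrates under KOAc, and the neutral amine N-oxide turns C–B into C–O by 1,2-migration without the hydroxide that would open the lactone.

Step 2
Reactants: 3 5-bromo-3-hydroxy-2H-pyran-2-one
Product: 4 5-bromo-2-oxo-2H-pyran-3-yl acetate
Conditions: Ac2O, pyridine, CH2Cl2, 0 °C to rt
Reagents that add atoms: acetic anhydride, CC(=O)OC(C)=O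
Why: O-Acylation of an acidic enolic hydroxyl, comparable to an electron-poor phenol, is fast under a mild amine base, and the acetate removes the donor character of the C3 oxygen that would otherwise work against the cycloaddition.

Step 3
Reactants: 5 2-methoxyphenol; 6 trichloroethylene
Product: 8 1-{[(E)-1,2-dichloroethenyl]oxy}-2-methoxybenzene, via dichloroacetylene 7 (not isolated)
Conditions: K2CO3, DMF, 70 °C
Reagents that add atoms: none
Why: Elimination–addition: carbonate strips HCl from 6, the phenoxide of 5 adds to the resulting dichloroacetylene, and anti protonation of the vinyl anion places the two chlorines trans, which sets the E geometry (erased again in the next step).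

Step 4
Reactants: 8 1-{[(E)-1,2-dichloroethenyl]oxy}-2-methoxybenzene
Product: 11 1-(ethynyloxy)-2-methoxybenzene, via chloroethynyl ether 9 (not isolated), via lithium acetylide 10 (not isolated)
Conditions: n-BuLi (2.3 equiv), Et2O, −78 to −40 °C; then sat. aq. NH4Cl, −78 °C; used promptly as a cold solution
Reagents that add atoms: none
Why: Dichlorovinyl ether route to ynol ethers: the first equivalent of n-BuLi effects beta-elimination of LiCl, the second performs chlorine–lithium exchange on the chloroalkyne, and protonation of the acetylide gives the terminal ynol ether, the methoxyarene being inert to n-BuLi at this temperature.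

Step 5
Reactants: 4 5-bromo-2-oxo-2H-pyran-3-yl acetate; 11 1-(ethynyloxy)-2-methoxybenzene
Product: 13 5-bromo-2-(2-methoxyphenoxy)phenyl acetate, via bridged lactone 12 (not isolated)
Conditions: 11 (2.5 equiv, syringe pump), BHT (cat.), toluene, 100 °C, Ar; −CO2
Reagents that add atoms: none
Why: Inverse-electron-demand Diels–Alder reaction followed by retro-Diels–Alder loss of CO2, the established conversion of 2-pyrones and alkynes into benzenes, for which the cycloadditions of 3,5-dibromo-2-pyrone with electron-rich partners are the closest models. The HOMO of 11 is concentrated on its terminal carbon and the LUMO of 4 on C6, the far end of the dienoate, so the [4+2] transition state is concerted but asynchronous, with C2'–C3' forming ahead of C1'–C6'. Ring B thus closes by an intermolecular [4+2] cycloaddition that makes two sigma bonds of a six-membered ring at once, and it becomes aromatic when the lactone bridge of 12 departs as CO2. The two bridgehead stereocentres of 12 arise as a racemate, are tied to each other by the bicycle and vanish on aromatisation, so no stereocontrol is called for. The selectivity that is needed is regiochemical, aryloxy carbon to C3 of the pyrone, and the matched polarisation secures it, since the reverse orientation would build negative charge where the lactone carbonyl cannot accept it. The acetate and the C5 bromine keep the LUMO of 4 low, 11 has no beta C–H bond for retro-ene collapse to a ketene, and slow addition in the presence of BHT holds back its oligomerisation.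

Step 6
Reactants: 13 5-bromo-2-(2-methoxyphenoxy)phenyl acetate
Product: 15 5-bromo-2-(2-hydroxyphenoxy)phenol, via phenol acetate 14 (not isolated)
Conditions: BBr3 (3 equiv), CH2Cl2, −78 °C to rt; then MeOH, 40 °C
Reagents that add atoms: none
Why: Lewis acid ether cleavage: BBr3 binds the ring A methoxy oxygen and bromide removes the methyl group by SN2 attack, the diaryl ether and the aryl bromide being inert, and the HBr released on the methanol quench catalyses transesterification of the aryl acetate, so both hydroxyls are freed in one flask.

Step 7
Reactants: 15 5-bromo-2-(2-hydroxyphenoxy)phenol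
Product: 16 2,3,4-tribromo-6-(3,5-dibromo-2-hydroxyphenoxy)phenol (target)
Conditions: Br2 (4.1 equiv), NaOAc, AcOH–H2O, 0 °C to rt
Reagents that add atoms: bromine, BrBr
Why: Electrophilic aromatic substitution: each free hydroxyl outranks the diaryl ether oxygen as a donor and has exactly one ortho and one para position open (C3 and C5 in ring A, C5' and C3' in ring B), the acetate buffer favours the phenol-directed pathway, and the known exhaustive bromination of 3-bromophenol to its 2,3,4,6-tetrabromide shows that sites next to a resident bromine are still reached.

Compound list
1 | 3,5-dibromo-2H-pyran-2-one | O=c1occ(Br)cc1Br | starting material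
2 | 5-bromo-3-(4,4,5,5-tetramethyl-1,3,2-dioxaborolan-2-yl)-2H-pyran-2-one (not isolated) | O=c1occ(Br)cc1B1OC(C)(C)C(C)(C)O1 | intermediate
3 | 5-bromo-3-hydroxy-2H-pyran-2-one | O=c1occ(Br)cc1O | intermediate
4 | 5-bromo-2-oxo-2H-pyran-3-yl acetate | CC(=O)Oc1cc(Br)coc1=O | intermediate
5 | 2-methoxyphenol | COc1ccccc1O | starting material
6 | trichloroethylene | ClC=C(Cl)Cl | starting material
7 | dichloroacetylene (not isolated) | ClC#CCl | intermediate
8 | 1-{[(E)-1,2-dichloroethenyl]oxy}-2-methoxybenzene | COc1ccccc1O/C(Cl)=C\Cl | intermediate
9 | 1-[(chloroethynyl)oxy]-2-methoxybenzene (not isolated) | COc1ccccc1OC#CCl | intermediate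
10 | lithium (2-methoxyphenoxy)acetylide (not isolated) | COc1ccccc1OC#C[Li] | intermediate
11 | 1-(ethynyloxy)-2-methoxybenzene | COc1ccccc1OC#C | intermediate
12 | 7-bromo-5-(2-methoxyphenoxy)-3-oxo-2-oxabicyclo[2.2.2]octa-5,7-dien-4-yl acetate (racemic, one enantiomer drawn; not isolated) | O=C1O[C@@H]2C(Br)=C[C@@]1(OC(C)=O)C(Oc1ccccc1OC)=C2 | intermediate
13 | 5-bromo-2-(2-methoxyphenoxy)phenyl acetate | COc1ccccc1Oc1ccc(Br)cc1OC(C)=O | intermediate
14 | 5-bromo-2-(2-hydroxyphenoxy)phenyl acetate (not isolated) | CC(=O)Oc1cc(Br)ccc1Oc1ccccc1O | intermediate
15 | 5-bromo-2-(2-hydroxyphenoxy)phenol | Oc1ccccc1Oc1ccc(Br)cc1O | intermediate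
16 | 2,3,4-tribromo-6-(3,5-dibromo-2-hydroxyphenoxy)phenol | Oc1c(Br)cc(Br)cc1Oc1cc(Br)c(Br)c(Br)c1O | target

Total step count: 7.
Longest linear sequence: 5 steps (1, 2, 5, 6, 7, or equally 3, 4, 5, 6, 7).

Steps most likely to fail

Step 5. The cycloaddition may be outrun by thermal oligomerisation of the ynol ether, or the regiocontrol may erode. The fallback gives up the ring synthesis and joins two arenes. It sets out from 5. Chan–Lam coupling with purchased (4-bromo-2-methoxyphenyl)boronic acid (Cu(OAc)2, pyridine, 4 Å molecular sieves, CH2Cl2, air, rt) leaves the aryl bromide untouched. It should give 4-bromo-2-methoxy-1-(2-methoxyphenoxy)benzene F1. BBr3 in CH2Cl2 then removes both methyl groups, and the route is rejoined at 15.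

Step 1. Several processes may interfere: loss of site preference in the oxidative addition, protodeboronation of the C3 boronate, its Suzuki-type coupling with unreacted bromide, or damage to the lactone during oxidation. The fallback forms the C3–O bond directly, without boron. It sets out from 1. Palladium-catalysed C–O coupling with (E)-benzaldoxime as a hydroxide surrogate (Pd2(dba)3, tBuBrettPhos, Cs2CO3, 1,4-dioxane, 60 to 80 °C) should give (E)-benzaldehyde O-(5-bromo-2-oxo-2H-pyran-3-yl)oxime F2. Under the same carbonate base this eliminates benzonitrile and returns to the route at 3.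

Step 7. Three processes may interfere: bromination directed by the ether oxygen (para to it, at C4 of ring A) may compete with the second hydroxyl-directed bromination of that ring, the crowded C5' position may lag, or bromination may run beyond four substitutions. The fallback splits the exhaustive bromination into two operations steered by different mechanisms. It sets out from 15. Two equivalents of benzyltrimethylammonium tribromide (CH2Cl2–MeOH, rt) should fill only the two positions para to the hydroxyls and give 4-bromo-2-(4,5-dibromo-2-hydroxyphenoxy)phenol F3. NBS (2 equiv) with catalytic diisopropylamine in CH2Cl2 is an ortho-selective bromination that delivers bromine through a hydrogen-bonded N-bromoamine. It should then fill C3 and C5' and arrive at 16.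

Further compounds
F1 | step 5 | 4-bromo-2-methoxy-1-(2-methoxyphenoxy)benzene | COc1ccccc1Oc1ccc(Br)cc1OC
F2 | step 1 | (E)-benzaldehyde O-(5-bromo-2-oxo-2H-pyran-3-yl)oxime | O=c1occ(Br)cc1O/N=C/c1ccccc1
F3 | step 7 | 4-bromo-2-(4,5-dibromo-2-hydroxyphenoxy)phenol | Oc1ccc(Br)cc1Oc1cc(Br)c(Br)cc1O
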